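**Plan**

1. Retrosynthetic cuts, in order: C6–C1'' (ring-A carbon to the CH2 of the C10 chain); then C2–C1' (pyranone C2 to ring B), which leaves a 6-iodochromone; in the chain, C2''–C1''' (to the prenyl CH2), which leaves a senecioyl imide.
2. Forward: rings A/C come as 5,7-dihydroxychromone (7-O-MOM, C6 iodination, 5-O-MOM); ring B is added at C2 by Rh-catalysed 1,4-addition; the chain is made by dienolate prenylation, reduction and iodination; the two halves are joined at C6 by a Pd-catalysed alkylzinc coupling; acetal removal ends the route.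
3. Enabling feature: C6 is the one ring-A carbon ortho to the C5 hydroxyl that is hydrogen-bonded to the C4 carbonyl, so iodine is expected to enter at C6 and not at C8. The resulting C6–I bond, flanked by two small acetal oxygens, is the only site a Pd/zinc coupling can address.
4. Why this event: C1'' is homoallylic and C2'' is sp3, so no [3,3] shift from O5 or O7 can deliver the chain, and phenoxide C-alkylation with a β-branched primary halide neither works nor tells C6 from C8. A base-free two-electron sp2–sp3 coupling moves the intact chiral C10 unit onto the intact flavanone.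
5. Stereochemistry: C2 (S) from the chiral Rh–bisphosphine catalyst; C2'' from the (R)-4-benzyloxazolidinone in the dienolate alkylation (it is (R) in lavandulol and (S) in the target only through a CIP priority change). Neither centre is touched afterwards.

Key step: step 11

Assumption: the (S)-bisphosphine is taken to deliver the aryl group to the same enone face of the chromone as in cyclic enones, which corresponds to (2S); if the sense proves opposite, the (R)-ligand is used and nothing else changes.

**Route**

Step 1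
Reactants: 1 5,7-dihydroxy-4H-chromen-4-one
Product: 2 5-hydroxy-7-(methoxymethoxy)-4H-chromen-4-one
Conditions: MOMCl (1.1 equiv), i-Pr2NEt, DMF/CH2Cl2, 0 °C → rt
Reagents that add atoms: chloromethyl methyl ether, COCCl
Why: Williamson-type acetal ether formation, in which the C7 hydroxyl (a vinylogous acid para to the C4 carbonyl) is alkylated while the C5 hydroxyl stays locked in its hydrogen bond to C4=O.

Step 2
Reactants: 2 5-hydroxy-7-(methoxymethoxy)-4H-chromen-4-one
Product: 3 5-hydroxy-6-iodo-7-(methoxymethoxy)-4H-chromen-4-one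
Conditions: BnNMe3·ICl2 (1.05 equiv), CaCO3, CH2Cl2/MeOH (5:2), rt
Reagents that add atoms: benzyltrimethylammonium dichloroiodate, C[N+](C)(C)Cc1ccccc1.Cl[I-]Cl
Why: Electrophilic aromatic iodination in which the free, chelated C5 phenol directs iodine to its only open ortho carbon C6 (the site selectivity known for 5-hydroxy-7-alkoxy chromones and flavones with this reagent), while CaCO3 takes up HCl so that the acetal survives.

Step 3
Reactants: 3 5-hydroxy-6-iodo-7-(methoxymethoxy)-4H-chromen-4-one
Product: 5 6-iodo-5,7-bis(methoxymethoxy)-4H-chromen-4-one, via sodium phenoxide 4 (not isolated)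
Conditions: NaH, DMF, 0 °C; then MOMCl, 0 °C → rt
Reagents that add atoms: chloromethyl methyl ether, COCCl
Why: Williamson ether synthesis in which NaH breaks the O5–H···O=C4 chelate irreversibly; the hindered oxygen is protected at this stage because the chromone has no stereocentre and no base-labile C2–O bond yet.

Step 4
Reactants: 6 4-bromo-3-methoxyphenol
Product: 7 1-bromo-2-methoxy-4-(methoxymethoxy)benzene
Conditions: MOMCl, i-Pr2NEt, CH2Cl2, 0 °C → rt
Reagents that add atoms: chloromethyl methyl ether, COCCl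
Why: Williamson-type MOM ether formation on the only acidic group of 6.

Step 5
Reactants: 7 1-bromo-2-methoxy-4-(methoxymethoxy)benzene
Product: 10 [2-methoxy-4-(methoxymethoxy)phenyl]boronic acid, via aryllithium 8 (not isolated), via lithium borate 9 (not isolated)
Conditions: n-BuLi, THF, −78 °C; B(Oi-Pr)3, −78 °C → rt; aq. HCl to pH 6, 0 °C
Reagents that add atoms: triisopropyl borate, CC(C)OB(OC(C)C)OC(C)C; water, O
Why: Bromine–lithium exchange at −78 °C (faster than acetal-directed ortho-lithiation), borylation of the aryllithium with the trialkyl borate and mild hydrolysis of the ate complex, which the MOM ether should tolerate at pH 6.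

Step 6
Reactants: 5 6-iodo-5,7-bis(methoxymethoxy)-4H-chromen-4-one; 10 [2-methoxy-4-(methoxymethoxy)phenyl]boronic acid
Product: 11 (2S)-6-iodo-2-[2-methoxy-4-(methoxymethoxy)phenyl]-5,7-bis(methoxymethoxy)-2,3-dihydro-4H-chromen-4-one
Conditions: [RhOH(cod)]2 (3 mol %), (S)-MeO-F12-BIPHEP (6.6 mol %), 10 (3 equiv, in portions), toluene/H2O (10:1), 30 °C
Reagents that add atoms: none
Why: Hayashi–Miyaura rhodium-catalysed asymmetric 1,4-addition of an arylboronic acid to a chromone, in which aryl–Rh inserts the C2=C3 bond on the face left open by the electron-poor chiral bisphosphine and so sets C2 as (S); the base-free medium should keep the flavanone from opening to the chalcone, and the hindered C6–I bond is not expected to add to Rh(I) at 30 °C.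

Step 7
Reactants: 12 (4R)-4-benzyl-1,3-oxazolidin-2-one; 13 3-methylbut-2-enoyl chloride
Product: 15 (4R)-4-benzyl-3-(3-methylbut-2-enoyl)-1,3-oxazolidin-2-one, via lithiated oxazolidinone 14 (not isolated)
Conditions: n-BuLi, THF, −78 °C; then 13, −78 → 0 °C
Reagents that add atoms: none
Why: N-Acylation of the lithiated Evans oxazolidinone with the acid chloride; no amine base is present, so the senecioyl group should not be deconjugated.

Step 8
Reactants: 15 (4R)-4-benzyl-3-(3-methylbut-2-enoyl)-1,3-oxazolidin-2-one; 16 1-bromo-3-methylbut-2-ene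
Product: 18 (4R)-4-benzyl-3-[(2R)-5-methyl-2-(prop-1-en-2-yl)hex-4-enoyl]-1,3-oxazolidin-2-one, via sodium dienolate 17 (not isolated)
Conditions: NaHMDS, THF, −78 °C; then 16, −78 → −40 °C; AcOH quench
Reagents that add atoms: none
Why: Evans asymmetric alkylation in its deconjugative form: γ-deprotonation gives the sodium-chelated Z-dienolate, which should be alkylated at the α-carbon on the face opposite the C4 benzyl group of the auxiliary, setting the future C2'' centre as (2R) in the imide.

Step 9
Reactants: 18 (4R)-4-benzyl-3-[(2R)-5-methyl-2-(prop-1-en-2-yl)hex-4-enoyl]-1,3-oxazolidin-2-one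
Product: 19 (2R)-5-methyl-2-(prop-1-en-2-yl)hex-4-en-1-ol
Conditions: LiBH4, H2O (1 equiv), Et2O, 0 °C; aqueous work-up
Reagents that add atoms: none
Why: Reductive cleavage of the N-acyloxazolidinone with LiBH4, in which hydride attack on the exocyclic carbonyl should outrun enolisation of the β,γ-unsaturated imide, so the centre and the terminal double bond stay in place and the auxiliary is recovered.

Step 10
Reactants: 19 (2R)-5-methyl-2-(prop-1-en-2-yl)hex-4-en-1-ol
Product: 20 (3R)-3-(iodomethyl)-2,6-dimethylhepta-1,5-diene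
Conditions: PPh3, I2, imidazole, CH2Cl2, 0 °C → rt
Reagents that add atoms: iodine, II
Why: Garegg–Samuelsson (Appel-type) iodination by SN2 displacement of the alkoxyphosphonium group at the primary carbon, one atom away from the stereocentre, which is not touched.

Step 11
Reactants: 20 (3R)-3-(iodomethyl)-2,6-dimethylhepta-1,5-diene; 11 (2S)-6-iodo-2-[2-methoxy-4-(methoxymethoxy)phenyl]-5,7-bis(methoxymethoxy)-2,3-dihydro-4H-chromen-4-one
Product: 22 (2S)-2-[2-methoxy-4-(methoxymethoxy)phenyl]-5,7-bis(methoxymethoxy)-6-[(2S)-5-methyl-2-(prop-1-en-2-yl)hex-4-en-1-yl]-2,3-dihydro-4H-chromen-4-one, via lavandulylzinc iodide 21 (not isolated)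
Conditions: Zn dust (activated with BrCH2CH2Br/TMSCl), LiCl, THF, 40 °C; then 11, Pd(OAc)2 (5 mol %), SPhos (10 mol %), THF, 25 → 45 °C
Reagents that add atoms: none
Why: Negishi cross-coupling: Pd(0)/SPhos inserts into the C6–I bond of 11, the primary alkyl group of 21 passes from zinc to palladium, and reductive elimination forms the C6–C1'' bond. The closest known reaction type is the Pd/dialkylbiarylphosphine coupling of functionalised primary alkylzinc halides with di-ortho-substituted, electron-rich aryl iodides in the presence of ketones. No ring is closed. No stereocentre is formed: C2'' is β to the metal with no enolisable or ionisable position next to it, and the neutral, base-free medium leaves the C2–O1 bond and the C3 protons alone, so both centres should be carried through unchanged. The step needs site selectivity (secured by the single C–I bond placed at C6 in step 2), reductive elimination ahead of β-hydride elimination of the β-branched alkylpalladium (secured by the bulky electron-rich ligand, possibly helped by zinc coordination to the two flanking acetal oxygens) and chemoselectivity over the C4 ketone (alkylzinc halides do not add to ketones).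

Step 12
Reactants: 22 (2S)-2-[2-methoxy-4-(methoxymethoxy)phenyl]-5,7-bis(methoxymethoxy)-6-[(2S)-5-methyl-2-(prop-1-en-2-yl)hex-4-en-1-yl]-2,3-dihydro-4H-chromen-4-one
Product: 23 (2S)-5,7-dihydroxy-2-(4-hydroxy-2-methoxyphenyl)-6-[(2S)-5-methyl-2-(prop-1-en-2-yl)hex-4-en-1-yl]-2,3-dihydro-4H-chromen-4-one
Conditions: HCl (ca. 1.5 M) in MeOH/H2O, 40 °C, stopped at full conversion
Reagents that add atoms: none
Why: Acid-catalysed solvolysis of the three aryl methoxymethyl acetals (transacetalisation to dimethoxymethane), kept mild and short so that the isopropenyl and prenyl groups and the C2 centre should survive; no stereocentre is formed.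

**Compound list**

1 | 5,7-dihydroxy-4H-chromen-4-one | O=c1ccoc2cc(O)cc(O)c12 | starting material
2 | 5-hydroxy-7-(methoxymethoxy)-4H-chromen-4-one | O=c1ccoc2cc(OCOC)cc(O)c12 | intermediate
3 | 5-hydroxy-6-iodo-7-(methoxymethoxy)-4H-chromen-4-one | O=c1ccoc2cc(OCOC)c(I)c(O)c12 | intermediate
4 | sodium 6-iodo-7-(methoxymethoxy)-4-oxo-4H-chromen-5-olate | O=c1ccoc2cc(OCOC)c(I)c([O-])c12.[Na+] | intermediate (not isolated)
5 | 6-iodo-5,7-bis(methoxymethoxy)-4H-chromen-4-one | O=c1ccoc2cc(OCOC)c(I)c(OCOC)c12 | intermediate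
6 | 4-bromo-3-methoxyphenol | COc1cc(O)ccc1Br | starting material
7 | 1-bromo-2-methoxy-4-(methoxymethoxy)benzene | COCOc1ccc(Br)c(OC)c1 | intermediate
8 | [2-methoxy-4-(methoxymethoxy)phenyl]lithium | [Li]c1ccc(OCOC)cc1OC | intermediate (not isolated)
9 | lithium [2-methoxy-4-(methoxymethoxy)phenyl]tri(propan-2-yloxy)borate | [Li+].CC(C)O[B-](OC(C)C)(OC(C)C)c1ccc(OCOC)cc1OC | intermediate (not isolated)
10 | [2-methoxy-4-(methoxymethoxy)phenyl]boronic acid | COCOc1ccc(B(O)O)c(OC)c1 | intermediate
11 | (2S)-6-iodo-2-[2-methoxy-4-(methoxymethoxy)phenyl]-5,7-bis(methoxymethoxy)-2,3-dihydro-4H-chromen-4-one | O=C1C[C@@H](c2ccc(OCOC)cc2OC)Oc2cc(OCOC)c(I)c(OCOC)c12 | intermediate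
12 | (4R)-4-benzyl-1,3-oxazolidin-2-one | O=C1N[C@H](Cc2ccccc2)CO1 | starting material
13 | 3-methylbut-2-enoyl chloride | CC(C)=CC(=O)Cl | starting material
14 | (4R)-4-benzyl-3-lithio-1,3-oxazolidin-2-one | O=C1N([Li])[C@H](Cc2ccccc2)CO1 | intermediate (not isolated)
15 | (4R)-4-benzyl-3-(3-methylbut-2-enoyl)-1,3-oxazolidin-2-one | CC(C)=CC(=O)N1C(=O)OC[C@H]1Cc1ccccc1 | intermediate
16 | 1-bromo-3-methylbut-2-ene (prenyl bromide) | CC(C)=CCBr | starting material
17 | sodium (1Z)-1-[(4R)-4-benzyl-2-oxo-1,3-oxazolidin-3-yl]-3-methylbuta-1,3-dien-1-olate | C=C(C)/C=C(\[O-])N1C(=O)OC[C@H]1Cc1ccccc1.[Na+] | intermediate (not isolated)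
18 | (4R)-4-benzyl-3-[(2R)-5-methyl-2-(prop-1-en-2-yl)hex-4-enoyl]-1,3-oxazolidin-2-one | C=C(C)[C@@H](CC=C(C)C)C(=O)N1C(=O)OC[C@H]1Cc1ccccc1 | intermediate
19 | (2R)-5-methyl-2-(prop-1-en-2-yl)hex-4-en-1-ol [(R)-lavandulol] | C=C(C)[C@@H](CC=C(C)C)CO | intermediate
20 | (3R)-3-(iodomethyl)-2,6-dimethylhepta-1,5-diene | C=C(C)[C@@H](CC=C(C)C)CI | intermediate
21 | [(2R)-5-methyl-2-(prop-1-en-2-yl)hex-4-en-1-yl]zinc iodide | C=C(C)[C@@H](CC=C(C)C)C[Zn]I | intermediate (not isolated)
22 | (2S)-2-[2-methoxy-4-(methoxymethoxy)phenyl]-5,7-bis(methoxymethoxy)-6-[(2S)-5-methyl-2-(prop-1-en-2-yl)hex-4-en-1-yl]-2,3-dihydro-4H-chromen-4-one | C=C(C)[C@@H](CC=C(C)C)Cc1c(OCOC)cc2c(c1OCOC)C(=O)C[C@@H](c1ccc(OCOC)cc1OC)O2 | intermediate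
23 | (2S)-5,7-dihydroxy-2-(4-hydroxy-2-methoxyphenyl)-6-[(2S)-5-methyl-2-(prop-1-en-2-yl)hex-4-en-1-yl]-2,3-dihydro-4H-chromen-4-one | C=C(C)[C@@H](CC=C(C)C)Cc1c(O)cc2c(c1O)C(=O)C[C@@H](c1ccc(O)cc1OC)O2 | target

**Count and risks**

Total step count: 12. Longest linear sequence: 6 steps (7, 8, 9, 10, 11, 12; the chromone branch 1, 2, 3, 6, 11, 12 is equally long).

Steps most likely to fail:

(1) Step 11. Transmetalation and reductive elimination at the doubly ortho-oxygenated C6 may be slow. That would let β-hydride elimination of the alkylpalladium or proto-deiodination take over, and forcing the reaction would expose the C2–O1 bond to zinc-salt-mediated ring opening and loss of configuration at C2. The fallback makes the same bond before C2 exists. It sets out from 5 and 20: lavandulylzinc iodide 21 is coupled with iodochromone 5 under forcing conditions (Pd-PEPPSI-IPent, THF/NMP, 65 °C), which 5 can bear because it has no stereocentre and no benzylic C–O bond. This should give 5,7-bis(methoxymethoxy)-6-[(2S)-5-methyl-2-(prop-1-en-2-yl)hex-4-en-1-yl]-4H-chromen-4-one F1. Rh-catalysed asymmetric 1,4-addition of 10 under the conditions of step 6 (the isolated alkenes should not insert) then comes back to the route at 22.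

(2) Step 6. Arylrhodium(I) may add oxidatively into the C6–I bond, the electron-rich 5-alkoxychromone may insert slowly into the hindered ortho-methoxyaryl–Rh bond, and 10 may protodeboronate. The fallback arylates before iodinating. It sets out from 2: Rh-catalysed addition of 10 to 2 (no C–I bond, carbonyl activated by the O5–H hydrogen bond) should give (2S)-5-hydroxy-2-[2-methoxy-4-(methoxymethoxy)phenyl]-7-(methoxymethoxy)-2,3-dihydro-4H-chromen-4-one F2. Iodination with BnNMe3·ICl2/CaCO3, which attacks the free phenol ring and not the ring-B ethers, should give (2S)-5-hydroxy-6-iodo-2-[2-methoxy-4-(methoxymethoxy)phenyl]-7-(methoxymethoxy)-2,3-dihydro-4H-chromen-4-one F3. MOMCl/i-Pr2NEt (no strong base, so C2 is safe) comes back to the route at 11.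

(3) Step 12. Acid may promote Markovnikov addition of O5–H, O7–H or methanol to the isopropenyl and prenyl double bonds (chroman formation), and may open the pyranone and epimerise C2. The fallback exchanges the acetals for silyl ethers before the chain is attached. It sets out from 11: HCl/MeOH, with no alkene yet present, should give (2S)-5,7-dihydroxy-2-(4-hydroxy-2-methoxyphenyl)-6-iodo-2,3-dihydro-4H-chromen-4-one F4. TESOTf/2,6-lutidine should give (2S)-6-iodo-2-{2-methoxy-4-[(triethylsilyl)oxy]phenyl}-5,7-bis[(triethylsilyl)oxy]-2,3-dihydro-4H-chromen-4-one F5. Negishi coupling with 21 as in step 11 should give (2S)-2-{2-methoxy-4-[(triethylsilyl)oxy]phenyl}-6-[(2S)-5-methyl-2-(prop-1-en-2-yl)hex-4-en-1-yl]-5,7-bis[(triethylsilyl)oxy]-2,3-dihydro-4H-chromen-4-one F6. Pyridine-buffered HF·pyridine (THF, 0 °C) comes back to the route at 23.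

Further compounds
F1 | step 11 | 5,7-bis(methoxymethoxy)-6-[(2S)-5-methyl-2-(prop-1-en-2-yl)hex-4-en-1-yl]-4H-chromen-4-one | C=C(C)[C@@H](CC=C(C)C)Cc1c(OCOC)cc2occc(=O)c2c1OCOC
F2 | step 6 | (2S)-5-hydroxy-2-[2-methoxy-4-(methoxymethoxy)phenyl]-7-(methoxymethoxy)-2,3-dihydro-4H-chromen-4-one | O=C1C[C@@H](c2ccc(OCOC)cc2OC)Oc2cc(OCOC)cc(O)c12
F3 | step 6 | (2S)-5-hydroxy-6-iodo-2-[2-methoxy-4-(methoxymethoxy)phenyl]-7-(methoxymethoxy)-2,3-dihydro-4H-chromen-4-one | O=C1C[C@@H](c2ccc(OCOC)cc2OC)Oc2cc(OCOC)c(I)c(O)c12
F4 | step 12 | (2S)-5,7-dihydroxy-2-(4-hydroxy-2-methoxyphenyl)-6-iodo-2,3-dihydro-4H-chromen-4-one | O=C1C[C@@H](c2ccc(O)cc2OC)Oc2cc(O)c(I)c(O)c12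
F5 | step 12 | (2S)-6-iodo-2-{2-methoxy-4-[(triethylsilyl)oxy]phenyl}-5,7-bis[(triethylsilyl)oxy]-2,3-dihydro-4H-chromen-4-one | O=C1C[C@@H](c2ccc(O[Si](CC)(CC)CC)cc2OC)Oc2cc(O[Si](CC)(CC)CC)c(I)c(O[Si](CC)(CC)CC)c12
F6 | step 12 | (2S)-2-{2-methoxy-4-[(triethylsilyl)oxy]phenyl}-6-[(2S)-5-methyl-2-(prop-1-en-2-yl)hex-4-en-1-yl]-5,7-bis[(triethylsilyl)oxy]-2,3-dihydro-4H-chromen-4-one | C=C(C)[C@@H](CC=C(C)C)Cc1c(O[Si](CC)(CC)CC)cc2c(c1O[Si](CC)(CC)CC)C(=O)C[C@@H](c1ccc(O[Si](CC)(CC)CC)cc1OC)O2
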